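**Retrosynthetic overview** (flavanone numbering O1, C2 … C8a; primed atoms are the side chain)
1. Rings C and A are both opened in the last operation: C5–C4a (6π-electrocyclisation of a dienylketene) and O1–C8a (cyclodehydration) lead back to an open-chain δ-hydroxy-β,δ-diketone that ends in a 1,3-dioxin-4-one (masked acylketene).
2. The C4–C4a bond is cut (Claisen acylation of a dianion) into a β-hydroxy Weinreb amide that carries ring B and C2, and a keto-dioxinone that carries the side chain on the future C6.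
3. C2 is set by asymmetric hydrogenation of a β-keto ester; C3' is bought in a terpene diene and joined to the dioxinone by a Heck reaction.
4. Ring order: ring B is bought; ring C closes first and ring A second, in the same flask; ring A is built de novo, so C6 versus C8 is fixed by connectivity.

**Step 1**
Reactants: 1 2,2,6-trimethyl-4H-1,3-dioxin-4-one
Product: 2 5-iodo-2,2,6-trimethyl-4H-1,3-dioxin-4-one
Conditions: NIS (1.1 equiv), AcOH, 23 °C, dark
Reagents that add atoms: N-iodosuccinimide, O=C1CCC(=O)N1I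
Why: C5 is the nucleophilic α-carbon of a vinylogous ester, so electrophilic iodination (addition–elimination with NIS) takes place there only.

**Step 2**
Reactants: 2 5-iodo-2,2,6-trimethyl-4H-1,3-dioxin-4-one; 3 (S)-3,7-dimethylocta-1,6-diene ((S)-β-citronellene)
Product: 4 5-[(3S,1E)-3,7-dimethylocta-1,6-dien-1-yl]-2,2,6-trimethyl-4H-1,3-dioxin-4-one
Conditions: Pd(OAc)2 (5 mol %), n-Bu4NCl (1 equiv), NaHCO3 (2.5 equiv), DMF, 60 °C
Reagents that add atoms: none
Why: Mizoroki–Heck reaction under ligand-free Jeffery conditions, in which the alkenylpalladium species adds to the terminal CH2 of the monosubstituted alkene (the trisubstituted alkene is inert), β-hydride elimination into conjugation gives the (E)-diene, and the allylic stereocenter bought with 3 is not touched.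

**Step 3**
Reactants: 4 5-[(3S,1E)-3,7-dimethylocta-1,6-dien-1-yl]-2,2,6-trimethyl-4H-1,3-dioxin-4-one
Product: 6 5-[(3S,1E)-3,7-dimethylocta-1,6-dien-1-yl]-2,2-dimethyl-6-(2-oxopropyl)-4H-1,3-dioxin-4-one, via lithium dienolate 5 (not isolated)
Conditions: LiN(SiMe3)2 (1.1 equiv), THF, −78 °C; then AcCl (0.6 equiv), −78 °C; unreacted 4 recovered
Reagents that add atoms: acetyl chloride, CC(=O)Cl
Why: Kinetic γ-deprotonation of the 6-methyl group gives the cross-conjugated dienolate, which is C-acylated at the γ-carbon (vinylogous Claisen condensation, the standard entry to keto-dioxinones), part of the dienolate serving as base for the more acidic product and returning as recyclable 4.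

**Step 4**
Reactants: 7 4-(tert-butyldimethylsilyloxy)benzaldehyde
Product: 8 ethyl 3-[4-(tert-butyldimethylsilyloxy)phenyl]-3-oxopropanoate
Conditions: SnCl2 (10 mol %), ethyl diazoacetate (1.2 equiv), CH2Cl2, 23 °C
Reagents that add atoms: ethyl diazoacetate, CCOC(=O)C=[N+]=[N-]
Why: Roskamp homologation, in which Lewis-acid-promoted addition of the diazo ester to the aldehyde is followed by a 1,2-hydride shift with loss of dinitrogen to give the β-keto ester directly.

**Step 5**
Reactants: 8 ethyl 3-[4-(tert-butyldimethylsilyloxy)phenyl]-3-oxopropanoate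
Product: 9 ethyl (3S)-3-[4-(tert-butyldimethylsilyloxy)phenyl]-3-hydroxypropanoate
Conditions: [RuCl(p-cymene)((R)-BINAP)]Cl (0.5 mol %), H2 (30 bar), EtOH, 60 °C
Reagents that add atoms: none
Why: Noyori asymmetric hydrogenation of an ester-chelated β-keto ester, where the (R)-BINAP catalyst delivers hydride to the face that gives the (S)-carbinol in the aryl series (the aryl group outranks CH2CO2Et, so the descriptor is opposite to that of the alkyl series), and this carbinol becomes C2 of the flavanone.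

**Step 6**
Reactants: 9 ethyl (3S)-3-[4-(tert-butyldimethylsilyloxy)phenyl]-3-hydroxypropanoate
Product: 10 (3S)-3-[4-(tert-butyldimethylsilyloxy)phenyl]-3-hydroxy-N-methoxy-N-methylpropanamide
Conditions: MeNHOMe·HCl (2.5 equiv), i-PrMgCl (5.5 equiv), THF, −20 to 0 °C
Reagents that add atoms: N,O-dimethylhydroxylamine hydrochloride, CNOC.Cl
Why: Weinreb amidation of the ester by the magnesium amide made in the flask, with the free hydroxyl carried as its magnesium alkoxide and no bond to the stereocenter affected.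

**Step 7**
Reactants: 6 5-[(3S,1E)-3,7-dimethylocta-1,6-dien-1-yl]-2,2-dimethyl-6-(2-oxopropyl)-4H-1,3-dioxin-4-one; 10 (3S)-3-[4-(tert-butyldimethylsilyloxy)phenyl]-3-hydroxy-N-methoxy-N-methylpropanamide
Product: 13 6-[(6S)-6-[4-(tert-butyldimethylsilyloxy)phenyl]-6-hydroxy-2,4-dioxohexyl]-5-[(3S,1E)-3,7-dimethylocta-1,6-dien-1-yl]-2,2-dimethyl-4H-1,3-dioxin-4-one, via dilithium dianion 11 (not isolated), via lithium alkoxide 12 (not isolated)
Conditions: 6, LiN(i-Pr)2 (2.1 equiv), THF, −78 °C; 10, LiN(SiMe3)2 (1.0 equiv), THF, −78 °C; combine, −78 to −40 °C; aq NH4Cl; product used crude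
Reagents that add atoms: none
Why: Claisen-type acylation of a 1,3-dicarbonyl dianion (Harris–Weiler chemistry, as used for diketo-dioxinones), in which the terminal carbanion of the dianion adds to the Weinreb amide and the chelated tetrahedral adduct prevents over-addition, forming C4–C4a without touching the carbinol stereocenter.

**Step 8**
Reactants: 13 6-[(6S)-6-[4-(tert-butyldimethylsilyloxy)phenyl]-6-hydroxy-2,4-dioxohexyl]-5-[(3S,1E)-3,7-dimethylocta-1,6-dien-1-yl]-2,2-dimethyl-4H-1,3-dioxin-4-one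
Product: 17 (2S)-6-[(3S,1E)-3,7-dimethylocta-1,6-dien-1-yl]-5,7-dihydroxy-2-(4-hydroxyphenyl)-2,3-dihydro-4H-chromen-4-one, via dihydropyranone-dioxinone 14 (not isolated), via acylketene 15 (not isolated), via silyl-protected flavanone 16 (not isolated)
Conditions: PPTS (20 mol %), 4 Å MS, PhMe (0.01 M), 50 °C; then 110 °C; then HF·pyridine, THF, 0 °C
Reagents that add atoms: none
Why: Proposed new method: the δ-hydroxy-β-diketone first cyclodehydrates under mild acid to the 2,3-dihydro-4-pyranone 14 (ring C, known for aldol adducts of acetylacetone dianion), which fixes O1 on C8a, then at 110 °C the dioxinone loses acetone by retro-[4+2] to acylketene 15, whose C7 ketone enolises towards C8 to a dienylketene that closes by 6π-electrocyclisation between the ketene carbon C5 and the nucleophilic pyranone carbon C4a and tautomerises to the phloroglucinol ring A of 16 (the C5 substituent of the dioxinone blocks the aldol-type aromatisation and the alkylated O1 blocks pyranone formation), and fluoride finally frees the ring B phenol, the closest known reactions being dioxinone thermolysis with late-stage aromatisation to resorcylates and the dienylketene electrocyclisation that ends Danheiser benzannulations, while C2 stays (S) because no bond to it is made or broken and the side chain sits on C6 by connectivity.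

**Compound list**
1 | 2,2,6-trimethyl-4H-1,3-dioxin-4-one | CC1=CC(=O)OC(C)(C)O1 | starting material
2 | 5-iodo-2,2,6-trimethyl-4H-1,3-dioxin-4-one | CC1=C(I)C(=O)OC(C)(C)O1 | intermediate
3 | (S)-3,7-dimethylocta-1,6-diene ((S)-β-citronellene) | CC(C)=CCC[C@H](C)C=C | starting material
4 | 5-[(3S,1E)-3,7-dimethylocta-1,6-dien-1-yl]-2,2,6-trimethyl-4H-1,3-dioxin-4-one | CC(C)=CCC[C@H](C)/C=C/C1=C(C)OC(C)(C)OC1=O | intermediate
5 | lithium dienolate of 4 (lithium 5-[(3S,1E)-3,7-dimethylocta-1,6-dien-1-yl]-2,2-dimethyl-6-methylidene-6H-1,3-dioxin-4-olate) | CC(C)=CCC[C@H](C)/C=C/C1=C(O[Li])OC(C)(C)OC1=C | intermediate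
6 | 5-[(3S,1E)-3,7-dimethylocta-1,6-dien-1-yl]-2,2-dimethyl-6-(2-oxopropyl)-4H-1,3-dioxin-4-one | CC(C)=CCC[C@H](C)/C=C/C1=C(CC(C)=O)OC(C)(C)OC1=O | intermediate
7 | 4-(tert-butyldimethylsilyloxy)benzaldehyde | CC(C)(C)[Si](C)(C)Oc1ccc(C=O)cc1 | starting material
8 | ethyl 3-[4-(tert-butyldimethylsilyloxy)phenyl]-3-oxopropanoate | CCOC(=O)CC(=O)c1ccc(O[Si](C)(C)C(C)(C)C)cc1 | intermediate
9 | ethyl (3S)-3-[4-(tert-butyldimethylsilyloxy)phenyl]-3-hydroxypropanoate | CCOC(=O)C[C@@H](c1ccc(O[Si](C)(C)C(C)(C)C)cc1)O | intermediate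
10 | (3S)-3-[4-(tert-butyldimethylsilyloxy)phenyl]-3-hydroxy-N-methoxy-N-methylpropanamide | CON(C)C(=O)C[C@@H](c1ccc(O[Si](C)(C)C(C)(C)C)cc1)O | intermediate
11 | dilithium dianion of 6 (bis-enolate at the terminal methyl and at the ring-bound methylene) | CC(C)=CCC[C@H](C)/C=C/C1=C(O[Li])OC(C)(C)OC1=CC(=C)O[Li] | intermediate
12 | lithium alkoxide of 10 | CON(C)C(=O)C[C@@H](c1ccc(O[Si](C)(C)C(C)(C)C)cc1)O[Li] | intermediate
13 | 6-[(6S)-6-[4-(tert-butyldimethylsilyloxy)phenyl]-6-hydroxy-2,4-dioxohexyl]-5-[(3S,1E)-3,7-dimethylocta-1,6-dien-1-yl]-2,2-dimethyl-4H-1,3-dioxin-4-one | CC(C)=CCC[C@H](C)/C=C/C1=C(CC(=O)CC(=O)C[C@@H](c2ccc(O[Si](C)(C)C(C)(C)C)cc2)O)OC(C)(C)OC1=O | intermediate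
14 | 6-{[(2S)-2-[4-(tert-butyldimethylsilyloxy)phenyl]-4-oxo-3,4-dihydro-2H-pyran-6-yl]methyl}-5-[(3S,1E)-3,7-dimethylocta-1,6-dien-1-yl]-2,2-dimethyl-4H-1,3-dioxin-4-one | CC(C)=CCC[C@H](C)/C=C/C1=C(CC2=CC(=O)C[C@@H](c3ccc(O[Si](C)(C)C(C)(C)C)cc3)O2)OC(C)(C)OC1=O | intermediate
15 | acylketene 2-[(3S,1E)-3,7-dimethylocta-1,6-dien-1-yl]-3-oxo-4-[(2S)-2-[4-(tert-butyldimethylsilyloxy)phenyl]-4-oxo-3,4-dihydro-2H-pyran-6-yl]but-1-en-1-one | CC(C)=CCC[C@H](C)/C=C/C(=C=O)C(=O)CC1=CC(=O)C[C@@H](c2ccc(O[Si](C)(C)C(C)(C)C)cc2)O1 | intermediate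
16 | (2S)-2-[4-(tert-butyldimethylsilyloxy)phenyl]-6-[(3S,1E)-3,7-dimethylocta-1,6-dien-1-yl]-5,7-dihydroxy-2,3-dihydro-4H-chromen-4-one | CC(C)=CCC[C@H](C)/C=C/c1c(O)cc2c(c1O)C(=O)C[C@@H](c1ccc(O[Si](C)(C)C(C)(C)C)cc1)O2 | intermediate
17 | (2S)-6-[(3S,1E)-3,7-dimethylocta-1,6-dien-1-yl]-5,7-dihydroxy-2-(4-hydroxyphenyl)-2,3-dihydro-4H-chromen-4-one | CC(C)=CCC[C@H](C)/C=C/c1c(O)cc2c(c1O)C(=O)C[C@@H](c1ccc(O)cc1)O2 | target

**Total step count:** 8
**Longest linear sequence:** 5 steps (1 → 2 → 3 → 7 → 8, or 4 → 5 → 6 → 7 → 8)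

**Steps most likely to fail**

Step 8 is the largest risk. The acylketene may dimerise or be hydrolysed before the electrocyclisation, or the cyclodehydration may be incomplete when the ketene forms. The fallback sets out from 13 and separates the two ring closures. The PPTS stage alone is run and 14 is isolated. Compound 14 is then heated with 2-methylpropane-2-thiol in PhMe at 100 °C, so that the ketene is intercepted as S-tert-butyl 2-[(3S,1E)-3,7-dimethylocta-1,6-dien-1-yl]-3-oxo-4-[(2S)-2-[4-(tert-butyldimethylsilyloxy)phenyl]-4-oxo-3,4-dihydro-2H-pyran-6-yl]butanethioate F7. Thioester activation with AgOCOCF3 in CH2Cl2 at 23 °C then closes ring A by C-acylation at C4a at room temperature. This comes back to the route at 16, which is desilylated as before.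

Step 7 is the second risk. The alkoxide-bearing Weinreb amide may react sluggishly or undergo retro-aldol cleavage, and the polycarbonyl product is sensitive. The fallback sets out from 9 and replaces the acylation by an aldol addition and oxidation. Silylation with TBSCl and imidazole gives ethyl (3S)-3-(tert-butyldimethylsilyloxy)-3-[4-(tert-butyldimethylsilyloxy)phenyl]propanoate F3. Reduction with i-Bu2AlH in CH2Cl2 at −78 °C gives (3S)-3-(tert-butyldimethylsilyloxy)-3-[4-(tert-butyldimethylsilyloxy)phenyl]propanal F4. Addition of dianion 11 at −78 °C gives 6-[(6S)-6-(tert-butyldimethylsilyloxy)-6-[4-(tert-butyldimethylsilyloxy)phenyl]-4-hydroxy-2-oxohexyl]-5-[(3S,1E)-3,7-dimethylocta-1,6-dien-1-yl]-2,2-dimethyl-4H-1,3-dioxin-4-one F5 as a carbinol epimer mixture. Dess–Martin oxidation gives 6-[(6S)-6-(tert-butyldimethylsilyloxy)-6-[4-(tert-butyldimethylsilyloxy)phenyl]-2,4-dioxohexyl]-5-[(3S,1E)-3,7-dimethylocta-1,6-dien-1-yl]-2,2-dimethyl-4H-1,3-dioxin-4-one F6. CSA in MeOH–CH2Cl2 at 0 °C removes only the secondary silyl ether and comes back to the route at 13.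

Step 2 is the third risk. β-Hydride elimination towards C3' would give the allyl isomer, and chain walking could erode the C3' stereocenter. The fallback sets out from 3 and replaces the Heck reaction by borylation and cross-coupling. A boryl-Heck reaction (B-chlorocatecholborane, Pd2(dba)3, JessePhos, LiOTf, Cy2NMe, PhCF3, 70 °C) gives 2-[(3S,1E)-3,7-dimethylocta-1,6-dien-1-yl]-1,3,2-benzodioxaborole F1. Exchange with pinacol gives 2-[(3S,1E)-3,7-dimethylocta-1,6-dien-1-yl]-4,4,5,5-tetramethyl-1,3,2-dioxaborolane F2. Suzuki–Miyaura coupling of F2 with 2 (Pd(dppf)Cl2, K3PO4, THF–H2O, 50 °C) comes back to the route at 4.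

**Further compounds**
F1 | step 2 | 2-[(3S,1E)-3,7-dimethylocta-1,6-dien-1-yl]-1,3,2-benzodioxaborole | CC(C)=CCC[C@H](C)/C=C/B1Oc2ccccc2O1
F2 | step 2 | 2-[(3S,1E)-3,7-dimethylocta-1,6-dien-1-yl]-4,4,5,5-tetramethyl-1,3,2-dioxaborolane | CC(C)=CCC[C@H](C)/C=C/B1OC(C)(C)C(C)(C)O1
F3 | step 7 | ethyl (3S)-3-(tert-butyldimethylsilyloxy)-3-[4-(tert-butyldimethylsilyloxy)phenyl]propanoate | CCOC(=O)C[C@@H](c1ccc(O[Si](C)(C)C(C)(C)C)cc1)O[Si](C)(C)C(C)(C)C
F4 | step 7 | (3S)-3-(tert-butyldimethylsilyloxy)-3-[4-(tert-butyldimethylsilyloxy)phenyl]propanal | O=CC[C@@H](c1ccc(O[Si](C)(C)C(C)(C)C)cc1)O[Si](C)(C)C(C)(C)C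
F5 | step 7 | 6-[(6S)-6-(tert-butyldimethylsilyloxy)-6-[4-(tert-butyldimethylsilyloxy)phenyl]-4-hydroxy-2-oxohexyl]-5-[(3S,1E)-3,7-dimethylocta-1,6-dien-1-yl]-2,2-dimethyl-4H-1,3-dioxin-4-one | CC(C)=CCC[C@H](C)/C=C/C1=C(CC(=O)CC(O)C[C@@H](c2ccc(O[Si](C)(C)C(C)(C)C)cc2)O[Si](C)(C)C(C)(C)C)OC(C)(C)OC1=O
F6 | step 7 | 6-[(6S)-6-(tert-butyldimethylsilyloxy)-6-[4-(tert-butyldimethylsilyloxy)phenyl]-2,4-dioxohexyl]-5-[(3S,1E)-3,7-dimethylocta-1,6-dien-1-yl]-2,2-dimethyl-4H-1,3-dioxin-4-one | CC(C)=CCC[C@H](C)/C=C/C1=C(CC(=O)CC(=O)C[C@@H](c2ccc(O[Si](C)(C)C(C)(C)C)cc2)O[Si](C)(C)C(C)(C)C)OC(C)(C)OC1=O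
F7 | step 8 | S-tert-butyl 2-[(3S,1E)-3,7-dimethylocta-1,6-dien-1-yl]-3-oxo-4-[(2S)-2-[4-(tert-butyldimethylsilyloxy)phenyl]-4-oxo-3,4-dihydro-2H-pyran-6-yl]butanethioate | CC(C)=CCC[C@H](C)/C=C/C(C(=O)SC(C)(C)C)C(=O)CC1=CC(=O)C[C@@H](c2ccc(O[Si](C)(C)C(C)(C)C)cc2)O1
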